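**Retrosynthetic overview**

- The route rests on the dearomatised ring: a six-membered carbocycle whose quaternary carbon (methyl and prenyl) lies para to one ring carbonyl and between two oxygenated ring carbons. These two flanks differ only in what follows them, the ArCH2-bearing carbon on one side and the butanoyl-bearing carbon on the other.
- This ring is a 4,4-disubstituted cyclohex-2-enone with two further oxygens. It is the only ring built, by a catalytic enantioselective (4+2) cycloaddition of a 1-amino-3-siloxydiene with methacrolein; the arene is bought.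
- Last disconnection: the ArCH2–ring bond, by reductive alkylation of the acyl trione with an aryl aldehyde made from 2,4,6-trihydroxybenzaldehyde (O-methylation, Friedel–Crafts hexanoylation).
- The flanks are oxygenated one after the other. The alkene flank is stored as an oxirane; the saturated flank is dehydrogenated, β-hydroxylated and oxidised to a 1,3-dione, which is C-butanoylated by an O→C acyl shift. Only then is the oxirane isomerised to the third carbonyl, because the unsubstituted trione (and the 2,5-dienone) would be achiral.
- The prenyl group comes from the formyl group of the cycloadduct by two Wittig reactions.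

Key step: step 3

Assumption 1: the (4R,5R)-diol catalyst is taken to expose the face of hydrogen-bonded methacrolein that leads to the (S)-formyl enone; should the adduct prove to be (R), the (4S,5S)-diol is used and nothing else changes.
Assumption 2: the cyclic di- and triketones are written as keto tautomers although they should be largely enolised; the target is written as the dienol tautomer of the given structure.

**Route**

Step 1
Reactants: 1 (E)-4-methoxybut-3-en-2-one
Product: 2 (E)-4-(dimethylamino)but-3-en-2-one
Conditions: Me2NH (2 M in THF), THF, 0 °C → rt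
Reagents that add atoms: dimethylamine, CNC
Why: Conjugate addition–elimination on the β-alkoxy enone should go to completion because the vinylogous amide is more stabilised than the vinylogous ester.

Step 2
Reactants: 2 (E)-4-(dimethylamino)but-3-en-2-one
Product: 3 (E)-1-(dimethylamino)-3-(tert-butyldimethylsilyloxy)buta-1,3-diene
Conditions: KN(SiMe3)2, THF, −78 °C; t-BuMe2SiCl, −78 °C → rt
Reagents that add atoms: tert-butyldimethylsilyl chloride, CC(C)(C)[Si](C)(C)Cl
Why: Kinetic deprotonation of the methyl group gives the cross-conjugated potassium dienolate, which is silylated on oxygen (enolate O-silylation) with the E-enamine geometry retained.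

Step 3
Reactants: 3 (E)-1-(dimethylamino)-3-(tert-butyldimethylsilyloxy)buta-1,3-diene; 4 methacrolein
Product: 6 (S)-1-methyl-4-oxocyclohex-2-ene-1-carbaldehyde, via silyl enol ether cycloadduct 5 (not isolated)
Conditions: (4R,5R)-2,2-dimethyl-α,α,α′,α′-tetra(naphthalen-1-yl)-1,3-dioxolane-4,5-dimethanol (20 mol %), 4 (2 equiv), toluene, −80 °C; then 1 M HCl (aq.), THF, 0 °C
Reagents that add atoms: none
Why: One hydroxyl of the diol hydrogen-bonds to the formyl oxygen of 4 (reinforced by the second hydroxyl), lowering its LUMO, and diene 3 adds in a concerted, strongly asynchronous Diels–Alder reaction in which the unsubstituted diene terminus bonds to the enal CH2 ahead of the bond from the amino-bearing terminus to the α-carbon. The closest known reaction is the diol-catalysed cycloaddition of 1-amino-3-siloxybutadienes with α-substituted acroleins, of which this is the parent case. The six-membered carbocycle is closed by an intermolecular (4+2) cycloaddition that forms both ring bonds in one step. The quaternary stereocentre is set by the catalyst, a naphthyl group covering one face of the bound enal so that the diene approaches the open face in an endo sense, and having no α-hydrogen it cannot epimerise later. The step needs ortho regioselectivity and high facial selectivity; the first is secured by the matched polarisation of the amino and siloxy donors against the formyl acceptor, the second by the low temperature and non-coordinating solvent, in which the uncatalysed background reaction should be slow. Dilute acid then hydrolyses the silyl enol ether and eliminates dimethylamine from the position β to the new ketone, giving enone 6.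

Step 4
Reactants: 6 (S)-1-methyl-4-oxocyclohex-2-ene-1-carbaldehyde
Product: 7 (S)-4-(2-methoxyethenyl)-4-methylcyclohex-2-en-1-one (E/Z mixture)
Conditions: Ph3P(CH2OMe)Cl (1.1 equiv), KN(SiMe3)2 (1.05 equiv), THF, 0 °C; then 6, −78 → 0 °C
Reagents that add atoms: (methoxymethyl)triphenylphosphonium chloride, COC[P+](c1ccccc1)(c1ccccc1)c1ccccc1.[Cl-]
Why: Wittig olefination should take place at the non-enolisable aldehyde, which is far more electrophilic than the conjugated ketone, when a slight excess of ylide is used cold; the alkene geometry is irrelevant.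

Step 5
Reactants: 7 (S)-4-(2-methoxyethenyl)-4-methylcyclohex-2-en-1-one
Product: 8 (R)-2-(1-methyl-4-oxocyclohex-2-en-1-yl)acetaldehyde
Conditions: 1 M HCl (aq.), THF, 0 °C → rt
Reagents that add atoms: water, O
Why: Acid-catalysed enol ether hydrolysis (C-protonation, hydration of the oxocarbenium ion, loss of methanol) gives the homologated aldehyde without touching the enone or the quaternary centre, whose descriptor changes only through CIP priorities.

Step 6
Reactants: 8 (R)-2-(1-methyl-4-oxocyclohex-2-en-1-yl)acetaldehyde
Product: 9 (R)-4-methyl-4-(3-methylbut-2-en-1-yl)cyclohex-2-en-1-one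
Conditions: i-PrPPh3I (1.1 equiv), n-BuLi (1.05 equiv), THF, 0 °C; then 8, −78 → 0 °C
Reagents that add atoms: isopropyltriphenylphosphonium iodide, CC(C)[P+](c1ccccc1)(c1ccccc1)c1ccccc1.[I-]
Why: Wittig olefination of the unhindered aldehyde with the isopropylidene ylide should outrun any reaction at the enone at low temperature and gives the prenyl group with no geometric isomerism.

Step 7
Reactants: 9 (R)-4-methyl-4-(3-methylbut-2-en-1-yl)cyclohex-2-en-1-one
Product: 10 (4R)-2,3-epoxy-4-methyl-4-(3-methylbut-2-en-1-yl)cyclohexan-1-one (both oxirane diastereomers)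
Conditions: H2O2 (30 % aq.), NaOH (0.2 equiv), MeOH, 0 °C
Reagents that add atoms: hydrogen peroxide, OO
Why: Weitz–Scheffer nucleophilic epoxidation attacks only the electron-poor enone alkene and leaves the prenyl alkene alone; the two new oxirane centres may form on either face because both are erased in step 12.

Step 8
Reactants: 10 (4R)-2,3-epoxy-4-methyl-4-(3-methylbut-2-en-1-yl)cyclohexan-1-one
Product: 11 (4S)-5,6-epoxy-4-methyl-4-(3-methylbut-2-en-1-yl)cyclohex-2-en-1-one
Conditions: LiN(i-Pr)2, THF, −78 °C; then PhS(Cl)=N-t-Bu, −78 °C
Reagents that add atoms: none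
Why: Enolate dehydrogenation with a sulfinimidoyl chloride should be regiospecific because the amide base can only remove a CH2 proton on the saturated flank (the oxirane C–H is not enolisable); the sulfenylated enolate undergoes syn-elimination, and the new enone carries an oxirane on its other flank, so it is not the symmetric 2,5-dienone.

Step 9
Reactants: 11 (4S)-5,6-epoxy-4-methyl-4-(3-methylbut-2-en-1-yl)cyclohex-2-en-1-one
Product: 13 (4S)-2,3-epoxy-5-hydroxy-4-methyl-4-(3-methylbut-2-en-1-yl)cyclohexan-1-one, via β-boryl ketone 12 (not isolated)
Conditions: CuCl (5 mol %), NaOt-Bu (10 mol %), bis[2-(diphenylphosphino)phenyl] ether (5 mol %), B2pin2 (1.1 equiv), MeOH (2 equiv), THF, rt; then H2O2 (30 % aq.), pH 7 phosphate buffer, 0 °C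
Reagents that add atoms: hydrogen peroxide, OO
Why: Copper-catalysed conjugate borylation places boron on the enone β-carbon (a secondary carbon next to the quaternary one, as in 4,4-dialkylcyclohexenones), methanol protonates the copper enolate, and buffered peroxide oxidises the C–B bond with retention; the configuration of the new carbinol centre does not matter because it is oxidised in step 10.

Step 10
Reactants: 13 (4S)-2,3-epoxy-5-hydroxy-4-methyl-4-(3-methylbut-2-en-1-yl)cyclohexan-1-one
Product: 14 (4R)-5,6-epoxy-4-methyl-4-(3-methylbut-2-en-1-yl)cyclohexane-1,3-dione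
Conditions: Dess–Martin periodinane (1.2 equiv), CH2Cl2, 0 °C → rt
Reagents that add atoms: none
Why: Periodinane oxidation of a β-hydroxy ketone gives the 1,3-diketone under nearly neutral conditions that spare the oxirane and the alkene; the dione is not symmetric because one flank of the quaternary carbon is still an oxirane.

Step 11
Reactants: 14 (4R)-5,6-epoxy-4-methyl-4-(3-methylbut-2-en-1-yl)cyclohexane-1,3-dione
Product: 16 (4R)-2-butanoyl-5,6-epoxy-4-methyl-4-(3-methylbut-2-en-1-yl)cyclohexane-1,3-dione, via enol butanoate 15 (not isolated)
Conditions: PrCOCl (1.05 equiv), Et3N (2 equiv), MeCN, 0 °C; then 4-(dimethylamino)pyridine (20 mol %), rt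
Reagents that add atoms: butanoyl chloride, CCCC(=O)Cl
Why: O-Acylation of the vinylogous acid followed by the nucleophile-catalysed O→C acyl shift (acylpyridinium and dione enolate pair) leads to the chelated 2-acyl-1,3-dione; the only carbon between the two carbonyls lies on the formerly saturated flank, which fixes the butanoyl group on the correct side of the quaternary centre.

Step 12
Reactants: 16 (4R)-2-butanoyl-5,6-epoxy-4-methyl-4-(3-methylbut-2-en-1-yl)cyclohexane-1,3-dione
Product: 17 (4R)-2-butanoyl-4-methyl-4-(3-methylbut-2-en-1-yl)cyclohexane-1,3,5-trione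
Conditions: Pd(PPh3)4 (5 mol %), 1,2-bis(diphenylphosphino)ethane (5 mol %), toluene, 80 °C
Reagents that add atoms: none
Why: Isomerisation of an α,β-epoxy ketone to a β-diketone by zerovalent palladium (oxidative addition into the C–O bond next to the carbonyl, β-hydride elimination from the carbinol carbon, reductive elimination) turns the oxirane into the third ring carbonyl; since the butanoyl group already marks one flank, the trione keeps the configuration of the quaternary carbon.

Step 13
Reactants: 18 2,4,6-trihydroxybenzaldehyde
Product: 19 2,6-dihydroxy-4-methoxybenzaldehyde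
Conditions: Me2SO4 (1.0 equiv), K2CO3 (1.0 equiv), acetone, rt
Reagents that add atoms: dimethyl sulfate, COS(=O)(=O)OC
Why: Williamson etherification should occur at the 4-hydroxyl, the only one not hydrogen-bonded to the formyl group and the most acidic, and the hard sulfate electrophile favours O- over C-methylation.

Step 14
Reactants: 19 2,6-dihydroxy-4-methoxybenzaldehyde
Product: 20 3-hexanoyl-2,6-dihydroxy-4-methoxybenzaldehyde
Conditions: n-C5H11COCl (1.2 equiv), AlCl3 (3.5 equiv), CH2Cl2/PhNO2, 0 °C → rt
Reagents that add atoms: hexanoyl chloride, CCCCCC(=O)Cl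
Why: Friedel–Crafts acylation can give only one regioisomer because the two free ring positions are equivalent by symmetry and each is activated by three oxygen donors; the short reaction at or below room temperature should spare the methyl ether.

Step 15
Reactants: 17 (4R)-2-butanoyl-4-methyl-4-(3-methylbut-2-en-1-yl)cyclohexane-1,3,5-trione; 20 3-hexanoyl-2,6-dihydroxy-4-methoxybenzaldehyde
Product: 21 (4R)-2-butanoyl-6-[(3-hexanoyl-2,6-dihydroxy-4-methoxyphenyl)methyl]-3,5-dihydroxy-4-methyl-4-(3-methylbut-2-en-1-yl)cyclohexa-2,5-dien-1-one
Conditions: L-proline (20 mol %), diethyl 2,6-dimethyl-1,4-dihydropyridine-3,5-dicarboxylate (1.1 equiv), CH2Cl2, rt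
Reagents that add atoms: none
Why: Organocatalytic reductive alkylation (Knoevenagel condensation, then conjugate transfer hydrogenation): the one remaining acidic ring CH2 of 17 condenses with the aldehyde through its prolinium ion, and the alkylidene trione so formed is reduced by the dihydropyridine, which does not touch the ketones, the prenyl group or the quaternary centre.

**Compound list**

1 | (E)-4-methoxybut-3-en-2-one | CO/C=C/C(C)=O | starting material
2 | (E)-4-(dimethylamino)but-3-en-2-one | CN(C)/C=C/C(C)=O | intermediate
3 | (E)-1-(dimethylamino)-3-(tert-butyldimethylsilyloxy)buta-1,3-diene | CN(C)/C=C/C(=C)O[Si](C)(C)C(C)(C)C | intermediate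
4 | methacrolein | CC(=C)C=O | starting material
5 | (1S,2R)-4-[(tert-butyldimethylsilyl)oxy]-2-(dimethylamino)-1-methylcyclohex-3-ene-1-carbaldehyde (endo adduct, amino group cis to formyl) | O=C[C@@]1(C)CCC(O[Si](C)(C)C(C)(C)C)=C[C@H]1N(C)C | intermediate (not isolated)
6 | (S)-1-methyl-4-oxocyclohex-2-ene-1-carbaldehyde | O=C[C@]1(C)C=CC(=O)CC1 | intermediate
7 | (S)-4-(2-methoxyethenyl)-4-methylcyclohex-2-en-1-one (E/Z mixture) | COC=C[C@]1(C)C=CC(=O)CC1 | intermediate
8 | (R)-2-(1-methyl-4-oxocyclohex-2-en-1-yl)acetaldehyde | O=CC[C@]1(C)C=CC(=O)CC1 | intermediate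
9 | (R)-4-methyl-4-(3-methylbut-2-en-1-yl)cyclohex-2-en-1-one | CC(C)=CC[C@]1(C)C=CC(=O)CC1 | intermediate
10 | (4R)-2,3-epoxy-4-methyl-4-(3-methylbut-2-en-1-yl)cyclohexan-1-one (both oxirane diastereomers) | CC(C)=CC[C@]1(C)C2OC2C(=O)CC1 | intermediate
11 | (4S)-5,6-epoxy-4-methyl-4-(3-methylbut-2-en-1-yl)cyclohex-2-en-1-one | CC(C)=CC[C@]1(C)C2OC2C(=O)C=C1 | intermediate
12 | (4S)-2,3-epoxy-4-methyl-4-(3-methylbut-2-en-1-yl)-5-(4,4,5,5-tetramethyl-1,3,2-dioxaborolan-2-yl)cyclohexan-1-one | CC(C)=CC[C@]1(C)C2OC2C(=O)CC1B1OC(C)(C)C(C)(C)O1 | intermediate (not isolated)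
13 | (4S)-2,3-epoxy-5-hydroxy-4-methyl-4-(3-methylbut-2-en-1-yl)cyclohexan-1-one | CC(C)=CC[C@]1(C)C2OC2C(=O)CC1O | intermediate
14 | (4R)-5,6-epoxy-4-methyl-4-(3-methylbut-2-en-1-yl)cyclohexane-1,3-dione | CC(C)=CC[C@]1(C)C2OC2C(=O)CC1=O | intermediate
15 | (4R)-5,6-epoxy-4-methyl-4-(3-methylbut-2-en-1-yl)-3-oxocyclohex-1-en-1-yl butanoate (ester at the oxygen remote from the quaternary carbon) | CC(C)=CC[C@]1(C)C2OC2C(OC(=O)CCC)=CC1=O | intermediate (not isolated)
16 | (4R)-2-butanoyl-5,6-epoxy-4-methyl-4-(3-methylbut-2-en-1-yl)cyclohexane-1,3-dione | CC(C)=CC[C@]1(C)C2OC2C(=O)C(C(=O)CCC)C1=O | intermediate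
17 | (4R)-2-butanoyl-4-methyl-4-(3-methylbut-2-en-1-yl)cyclohexane-1,3,5-trione | CC(C)=CC[C@]1(C)C(=O)CC(=O)C(C(=O)CCC)C1=O | intermediate
18 | 2,4,6-trihydroxybenzaldehyde | O=Cc1c(O)cc(O)cc1O | starting material
19 | 2,6-dihydroxy-4-methoxybenzaldehyde | COc1cc(O)c(C=O)c(O)c1 | intermediate
20 | 3-hexanoyl-2,6-dihydroxy-4-methoxybenzaldehyde | CCCCCC(=O)c1c(OC)cc(O)c(C=O)c1O | intermediate
21 | (4R)-2-butanoyl-6-[(3-hexanoyl-2,6-dihydroxy-4-methoxyphenyl)methyl]-3,5-dihydroxy-4-methyl-4-(3-methylbut-2-en-1-yl)cyclohexa-2,5-dien-1-one | CCCCCC(=O)c1c(OC)cc(O)c(CC2=C(O)[C@@](C)(CC=C(C)C)C(O)=C(C(=O)CCC)C2=O)c1O | target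

**Step count and risks**

Total step count: 15. Longest linear sequence: 13 steps (steps 1–12 and 15); the aryl aldehyde arm (steps 13–14) is convergent.

The three steps most likely to fail:

1. Step 15. The aldehyde of 20 sits between two hydrogen-bonded hydroxyls on an electron-rich ring, so condensation may be slow. The transient alkylidene trione may also be captured by a second molecule of 17 before hydride transfer, giving a bis-adduct. The fallback sets out from 20 and makes the arene, not the trione, the electrophile. Reduction of the aldehyde alone (NaBH4, THF/MeOH, −20 °C) should give 1-[2,4-dihydroxy-3-(hydroxymethyl)-6-methoxyphenyl]hexan-1-one F1. Warming F1 with 17 in toluene at 80 °C should expel water to an ortho-quinone methide, which the enol carbon of 17 traps in a conjugate addition. No reducible alkylidene trione is involved, and the route is rejoined at 21.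

2. Step 12. The enolised acyl dione of 16 is a fairly strong acid and may protonate the ring-opened palladium intermediate, stalling the cycle before β-hydride elimination, or the zerovalent catalyst may be lost. The fallback sets out from 16 and replaces the redox-neutral isomerisation by reduction followed by oxidation. Organoselenium reductive opening of the epoxy ketone (Na[PhSeB(OEt)3] made from PhSeSePh and NaBH4, AcOH, EtOH, 0 °C) cleaves the C–O bond next to the carbonyl. It should give (4R)-2-butanoyl-5-hydroxy-4-methyl-4-(3-methylbut-2-en-1-yl)cyclohexane-1,3-dione F2. Periodinane oxidation of F2 rejoins the route at 17.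

3. Step 4. The basic ylide may add only slowly to the aldehyde on a quaternary carbon and instead deprotonate the enone at its CH2, starting aldol-type self-condensation with the aldehyde. The fallback sets out from 5 and olefinates while the ketone is still masked. After the cycloaddition, excess 4 is removed under vacuum and the same ylide is added to the crude silyl enol ether. This should give (1R,6R)-3-[(tert-butyldimethylsilyl)oxy]-6-(2-methoxyethenyl)-N,N,6-trimethylcyclohex-2-en-1-amine F3. Treatment of F3 with 1 M HCl in THF should hydrolyse both enol ethers and eliminate dimethylamine in one operation, rejoining the route at 8.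

Further compounds
F1 | step 15 | 1-[2,4-dihydroxy-3-(hydroxymethyl)-6-methoxyphenyl]hexan-1-one | CCCCCC(=O)c1c(OC)cc(O)c(CO)c1O
F2 | step 12 | (4R)-2-butanoyl-5-hydroxy-4-methyl-4-(3-methylbut-2-en-1-yl)cyclohexane-1,3-dione | CC(C)=CC[C@]1(C)C(O)CC(=O)C(C(=O)CCC)C1=O
F3 | step 4 | (1R,6R)-3-[(tert-butyldimethylsilyl)oxy]-6-(2-methoxyethenyl)-N,N,6-trimethylcyclohex-2-en-1-amine | COC=C[C@@]1(C)CCC(O[Si](C)(C)C(C)(C)C)=C[C@H]1N(C)C
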